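**Assumption:** Selaginellin U has no stereocentre and is achiral (the two para-oxygenated rings on the methylidene carbon are tautomerically equivalent), so no stereocontrol is needed.

## Retrosynthetic overview

1. Target 11 ⇐ Suzuki coupling at the aryl–Cl of 9 with boronic acid 10, and before that Sonogashira coupling at the aryl–Br of 7 with alkyne 8.
2. Key disconnection: both C–O bonds of the hydroxyfuchsone in 7 (the C=O and the C–OH) ⇐ the two C–F bonds of carbinol 4, by carbenium-activated hydrolytic substitution.
3. Carbinol 4 ⇐ 2-bromo-4-chlorotoluene 1 (lithiated between Br and Cl) plus 4,4'-difluorobenzophenone 2.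
4. No ring is built; all four six-membered rings are bought, and the quinone methide ring arises by dearomatising one fluorophenyl ring in the C–O step, before the acid-sensitive alkyne and biaryl are in place.

## Route

**Step 1**
Reactants: 1 2-bromo-4-chlorotoluene; 2 4,4'-difluorobenzophenone
Product: 4 (2-bromo-6-chloro-3-methylphenyl)bis(4-fluorophenyl)methanol, via aryllithium 3 (not isolated)
Conditions: LDA (commercial solution, 1.1 equiv), THF, −78 °C, 1 h; then 2 (1.05 equiv) in THF, −78 → −40 °C; H2O quench
Reagents that add atoms: none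
Why: Directed ortho-metalation removes the most acidic ring proton (C3–H, flanked by Br and Cl), and the aryllithium, kept at −78 °C to avoid aryne formation, undergoes 1,2-addition to the electron-poor, non-enolisable diaryl ketone.

**Step 2**
Reactants: 4 (2-bromo-6-chloro-3-methylphenyl)bis(4-fluorophenyl)methanol
Product: 7 4-[(2-bromo-6-chloro-3-methylphenyl)(4-hydroxyphenyl)methylidene]cyclohexa-2,5-dien-1-one, via triarylcarbenium ion 5 (not isolated), via monofluoro fuchsone 6 (not isolated)
Conditions: 65 wt% aq. H2SO4, 90 °C, PFA vessel; then ice-water, EtOAc extraction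
Reagents that add atoms: water, O
Why: Proposed new method: the acid ionises 4 to cation 5, whose charge is delocalised onto the fluorine-bearing para carbons (an α-fluorocarbenium resonance form); water adds there to a gem-fluorohydrin that irreversibly loses HF to give quinone methide 6, and O-protonation of 6 re-forms a cation that repeats the addition–elimination on the second ring to give 7, while hydration at the central carbon is reversible and unproductive and no neighbouring aryl or alkyne is yet present to trap the cation; the closest known reaction types are SNAr on triarylcarbenium ions (methoxy displaced by amines) and the sulfuric-acid hydrolysis of C–F bonds next to carbenium centres (benzotrifluoride to benzoic acid, perfluorotrityl cation to perfluorofuchsone).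

**Step 3**
Reactants: 7 4-[(2-bromo-6-chloro-3-methylphenyl)(4-hydroxyphenyl)methylidene]cyclohexa-2,5-dien-1-one; 8 4-ethynylphenol
Product: 9 4-[{6-chloro-2-[(4-hydroxyphenyl)ethynyl]-3-methylphenyl}(4-hydroxyphenyl)methylidene]cyclohexa-2,5-dien-1-one
Conditions: Pd(PhCN)2Cl2 (3 mol%), P(t-Bu)3·HBF4 (6 mol%), CuI (3 mol%), i-Pr2NH (5 equiv), DMF, 50 °C, slow addition of 8, Ar; AcOH work-up
Reagents that add atoms: none
Why: Sonogashira coupling with a monoligated Pd–P(t-Bu)3 catalyst inserts into the hindered C–Br bond at a temperature where the C–Cl bond is inert, and the fuchsone, present as its amine-stable phenolate and shielded at the central carbon by the 2,6-disubstituted ring, carries no tertiary alkoxide that could add to the new alkyne.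

**Step 4**
Reactants: 9 4-[{6-chloro-2-[(4-hydroxyphenyl)ethynyl]-3-methylphenyl}(4-hydroxyphenyl)methylidene]cyclohexa-2,5-dien-1-one; 10 4-hydroxyphenylboronic acid
Product: 11 Selaginellin U, 4-[{4'-hydroxy-3-[(4-hydroxyphenyl)ethynyl]-4-methylbiphenyl-2-yl}(4-hydroxyphenyl)methylidene]cyclohexa-2,5-dien-1-one
Conditions: XPhos Pd G3 (3 mol%), K3PO4 (5 equiv), 10 (1.8 equiv), dioxane/H2O 4:1, 90 °C, Ar; then AcOH to pH 5
Reagents that add atoms: none
Why: Suzuki–Miyaura coupling with a dialkylbiarylphosphine catalyst activates the ortho-substituted aryl chloride, unprotected 4-hydroxyphenylboronic acid couples cleanly under aqueous phosphate, and the internal diarylalkyne and the phenolate dye are stable to these conditions.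

## Compound list

1 | 2-bromo-4-chlorotoluene (2-bromo-4-chloro-1-methylbenzene) | Cc1ccc(Cl)cc1Br | starting material
2 | 4,4'-difluorobenzophenone | O=C(c1ccc(F)cc1)c1ccc(F)cc1 | starting material
3 | (2-bromo-6-chloro-3-methylphenyl)lithium | Cc1ccc(Cl)c([Li])c1Br | intermediate
4 | (2-bromo-6-chloro-3-methylphenyl)bis(4-fluorophenyl)methanol | Cc1ccc(Cl)c(C(O)(c2ccc(F)cc2)c2ccc(F)cc2)c1Br | intermediate
5 | (2-bromo-6-chloro-3-methylphenyl)bis(4-fluorophenyl)methylium hydrogen sulfate | Cc1ccc(Cl)c([C+](c2ccc(F)cc2)c2ccc(F)cc2)c1Br.OS(=O)(=O)[O-] | intermediate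
6 | 4-[(2-bromo-6-chloro-3-methylphenyl)(4-fluorophenyl)methylidene]cyclohexa-2,5-dien-1-one | Cc1ccc(Cl)c(C(=C2C=CC(=O)C=C2)c2ccc(F)cc2)c1Br | intermediate
7 | 4-[(2-bromo-6-chloro-3-methylphenyl)(4-hydroxyphenyl)methylidene]cyclohexa-2,5-dien-1-one | Cc1ccc(Cl)c(C(=C2C=CC(=O)C=C2)c2ccc(O)cc2)c1Br | intermediate
8 | 4-ethynylphenol | C#Cc1ccc(O)cc1 | starting material
9 | 4-[{6-chloro-2-[(4-hydroxyphenyl)ethynyl]-3-methylphenyl}(4-hydroxyphenyl)methylidene]cyclohexa-2,5-dien-1-one | Cc1ccc(Cl)c(C(=C2C=CC(=O)C=C2)c2ccc(O)cc2)c1C#Cc1ccc(O)cc1 | intermediate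
10 | 4-hydroxyphenylboronic acid | OB(O)c1ccc(O)cc1 | starting material
11 | Selaginellin U | Cc1ccc(-c2ccc(O)cc2)c(C(=C2C=CC(=O)C=C2)c2ccc(O)cc2)c1C#Cc1ccc(O)cc1 | target

## Step count and risks

Total step count: 4. Longest linear sequence: 4 (1 → 4 → 7 → 9 → 11).

Steps most likely to fail:

**Step 2 (proposed new C–O bond formation).** Para attack of water on cation 5 may be too slow, or the second substitution may stall at 6. The fallback uses known chemistry and sets out from 1. Aryllithium 3, generated as in step 1, is added to commercial 4,4'-dimethoxybenzophenone to give (2-bromo-6-chloro-3-methylphenyl)bis(4-methoxyphenyl)methanol F1. BBr3 (CH2Cl2, −78 °C to rt, aqueous work-up) then cleaves both methyl ethers, and the bis-phenol carbinol loses water spontaneously. The fallback comes back to the route at 7.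

**Step 3 (Sonogashira at the di-ortho-substituted bromide of an anionic dye).** Oxidative addition may be slow and 4-ethynylphenol may oligomerise or homocouple. The fallback reverses the polarity of the second aryl–alkyne bond and sets out from 7. Coupling 7 with the small, robust ethynyltrimethylsilane under the same Pd/Cu conditions gives 4-[{6-chloro-3-methyl-2-[(trimethylsilyl)ethynyl]phenyl}(4-hydroxyphenyl)methylidene]cyclohexa-2,5-dien-1-one F2. K2CO3/MeOH removes silicon to give 4-[(6-chloro-2-ethynyl-3-methylphenyl)(4-hydroxyphenyl)methylidene]cyclohexa-2,5-dien-1-one F3. A room-temperature Sonogashira coupling of F3 with cheap 4-iodophenol (Pd(PPh3)2Cl2, CuI, Et3N, DMF) comes back to the route at 9.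

**Step 4 (Suzuki at the hindered chloride next to the quinone methide).** The aryl–Pd intermediate may be diverted into intramolecular C–H arylation of a geminal ring, or oxidative addition on the electron-rich dye may be sluggish. The fallback is a leuco-dye detour that sets out from 9. NaBH4 (THF/MeOH, 0 °C) reduces the quinone methide to 4,4'-({6-chloro-2-[(4-hydroxyphenyl)ethynyl]-3-methylphenyl}methylene)diphenol F4. Suzuki coupling of F4 with 10 under the step 4 conditions gives 4,4'-({4'-hydroxy-3-[(4-hydroxyphenyl)ethynyl]-4-methylbiphenyl-2-yl}methylene)diphenol F5. DDQ (1 equiv, dioxane, 0 °C) re-oxidises the bis(hydroxyphenyl)methane and comes back to the route at 11.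

## Further compounds

F1 | step 2 | (2-bromo-6-chloro-3-methylphenyl)bis(4-methoxyphenyl)methanol | Cc1ccc(Cl)c(C(O)(c2ccc(OC)cc2)c2ccc(OC)cc2)c1Br
F2 | step 3 | 4-[{6-chloro-3-methyl-2-[(trimethylsilyl)ethynyl]phenyl}(4-hydroxyphenyl)methylidene]cyclohexa-2,5-dien-1-one | Cc1ccc(Cl)c(C(=C2C=CC(=O)C=C2)c2ccc(O)cc2)c1C#C[Si](C)(C)C
F3 | step 3 | 4-[(6-chloro-2-ethynyl-3-methylphenyl)(4-hydroxyphenyl)methylidene]cyclohexa-2,5-dien-1-one | Cc1ccc(Cl)c(C(=C2C=CC(=O)C=C2)c2ccc(O)cc2)c1C#C
F4 | step 4 | 4,4'-({6-chloro-2-[(4-hydroxyphenyl)ethynyl]-3-methylphenyl}methylene)diphenol | Cc1ccc(Cl)c(C(c2ccc(O)cc2)c2ccc(O)cc2)c1C#Cc1ccc(O)cc1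
F5 | step 4 | 4,4'-({4'-hydroxy-3-[(4-hydroxyphenyl)ethynyl]-4-methylbiphenyl-2-yl}methylene)diphenol | Cc1ccc(-c2ccc(O)cc2)c(C(c2ccc(O)cc2)c2ccc(O)cc2)c1C#Cc1ccc(O)cc1
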